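**Plan**

- Retrosynthetic cuts, in order: the oxolane O1–C2 bond (O–CH2) together with the bond from the ketone carbon to the 3,4,5-trimethoxyphenyl ring; then the C4–C5 bond between the ring carbons that carry CH2OH and the dimethoxyphenyl group.
- Enabling feature: the ring CH2 (C2) is β to the ketone carbonyl (O1–C2H2–C3H–C=O, a β-alkoxy ketone), so O1–C2 is the retron of an oxa-Michael addition to a 2-substituted aryl vinyl ketone. O1 and the carbonyl carbon are 1,4-related through C5–C4–C3, so both can be stored in one γ-lactone ring that is not in the target.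
- Forward: 3,4-dimethoxybenzaldehyde is joined to a bromomethyl butenolide (C4–C5 bond). The lactone is shifted to the benzylic oxygen and the primary alcohol tritylated. Aryllithium addition opens this temporary lactone and the freed alkoxide closes the oxolane on the methylene carbon in the same flask; detritylation ends the route.
- Stereochemistry: C5 (S) and C4 (R) come together from a catalyst-controlled, anti-selective Nozaki–Hiyama–Kishi allylation. C3 (R) comes from kinetic protonation of the ring-closed enolate on the face away from the CH2OTr group.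

Key step: step 3

Assumption: 3-(bromomethyl)furan-2(5H)-one is taken as a purchasable allylic bromide, and the (S,S)-ligand is taken to direct the allyl group to the Si face of the aldehyde; if the sense is opposite, the (R,R)-ligand is used.

**Step 1**
Reactants: 1 3,4-dimethoxybenzaldehyde; 2 3-(bromomethyl)furan-2(5H)-one
Product: 4 (4R)-4-[(S)-(3,4-dimethoxyphenyl)(hydroxy)methyl]-3-methylideneoxolan-2-one, via trimethylsilyl ether 3 (not isolated)
Conditions: CrCl2 (10 mol%), (S,S)-1,8-bis(4-isopropyl-4,5-dihydrooxazol-2-yl)-3,6-diphenyl-9H-carbazole (12 mol%), i-Pr2NEt (30 mol%), Mn powder, TMSCl, THF, rt; then 1 M HCl, THF, 0 °C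
Reagents that add atoms: none
Why: In this catalytic asymmetric Nozaki–Hiyama–Kishi allylation the allylchromium species from 2 should add through its γ-carbon in a closed six-membered chair transition state, the ring-locked E-type geometry of the allyl unit giving the anti adduct and the chiral bis(oxazoline) ligand on trivalent chromium selecting the Si face of the aldehyde, which sets the S carbinol and the R ring centre together.

**Step 2**
Reactants: 4 (4R)-4-[(S)-(3,4-dimethoxyphenyl)(hydroxy)methyl]-3-methylideneoxolan-2-one
Product: 6 (4R,5S)-5-(3,4-dimethoxyphenyl)-3-methylidene-4-[(trityloxy)methyl]oxolan-2-one, via hydroxymethyl lactone 5 (not isolated)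
Conditions: DBU (0.2 equiv), CH2Cl2, rt; then TrCl, DBU (1.5 equiv), 0 °C to rt
Reagents that add atoms: trityl chloride, ClC(c1ccccc1)(c1ccccc1)c1ccccc1
Why: Base-catalysed translactonisation (intramolecular transesterification) should move the acyl group from the primary to the benzylic oxygen, and selective O-tritylation of the primary alcohol so released pulls the equilibrium over, both stereocentres staying untouched so that the aryl and CH2OTr groups end trans on the new lactone.

**Step 3**
Reactants: 6 (4R,5S)-5-(3,4-dimethoxyphenyl)-3-methylidene-4-[(trityloxy)methyl]oxolan-2-one; 7 5-bromo-1,2,3-trimethoxybenzene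
Product: 12 [(3R,4R,5S)-5-(3,4-dimethoxyphenyl)-4-[(trityloxy)methyl]oxolan-3-yl](3,4,5-trimethoxyphenyl)methanone, via aryllithium 8 (not isolated), via lithium hemiketalate 9 (not isolated), via lithium alkoxide enone 10 (not isolated), via lithium enolate 11 (not isolated)
Conditions: 7, n-BuLi (1.0 equiv), THF, −78 °C; add to 6, THF, −78 °C; DMPU, −78 to 0 °C, 0.02 M; then −78 °C, inverse quench into AcOH/THF
Reagents that add atoms: none
Why: Proposed new method: aryllithium 8 should add to the lactone carbonyl of 6 to give the cyclic hemiketalate 9, which on warming opens to 10 and so unmasks at the same moment the benzylic alkoxide (the former lactone oxygen) and a 2-substituted aryl vinyl ketone; the alkoxide then adds to the methylene terminus to give enolate 11, a downhill step because an alkoxide is exchanged for a better stabilised aryl ketone enolate, and cold acetic acid delivers 12. The closest known reactions are the mono-addition of aryllithiums to γ-lactones at −78 °C, the base-mediated 5-endo-trig cyclisation of γ-hydroxy vinyl sulfones and hydroxy enones to oxolanes, and the kinetic ketonisation of exocyclic enolates to the less stable cis isomer. The oxolane ring closes in the 5-endo-trig mode (oxygen onto the exocyclic CH2 of the enone), which is geometrically strained but should be feasible because the acceptor is a strongly electrophilic aryl enone that rotates freely about the C3–C4 bond and no competing nucleophile is present in the dilute aprotic medium. The new stereocentre C3 (α to the ketone) is set by protonation of 11 on the face opposite the neighbouring trityloxymethyl group, which allylic strain against the enolate substituents pushes into a pseudoaxial position, so the aroyl group ends cis to CH2OTr; C4 and C5 are carried over unchanged from 6. The step needs the benzylic and not the primary oxygen to attack, and carbonyl addition in preference to conjugate addition of 8: the first is secured because the primary oxygen is a non-migrating trityl ether and the benzylic oxygen is released from the lactone only when the enone appears, the second by the hard aryllithium at −78 °C and by the stability of 9, which keeps the ketone masked until 8 is consumed.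

**Step 4**
Reactants: 12 [(3R,4R,5S)-5-(3,4-dimethoxyphenyl)-4-[(trityloxy)methyl]oxolan-3-yl](3,4,5-trimethoxyphenyl)methanone
Product: 13 [(3R,4R,5S)-5-(3,4-dimethoxyphenyl)-4-(hydroxymethyl)oxolan-3-yl](3,4,5-trimethoxyphenyl)methanone
Conditions: AcOH/THF/H2O (3:1:1), 40 °C
Reagents that add atoms: none
Why: Acid-catalysed solvolysis of the trityl ether (detritylation through the trityl cation, trapped by water) should free the primary alcohol under conditions too mild to enolise the aryl ketone or ionise the benzylic ether, so the three stereocentres are kept, the product being free to stand in ring–chain equilibrium with its cyclic hemiketal.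

**Compound list**

1 | 3,4-dimethoxybenzaldehyde | COc1ccc(C=O)cc1OC | starting material
2 | 3-(bromomethyl)furan-2(5H)-one | BrCC1=CCOC1=O | starting material
3 | (4R)-4-[(S)-(3,4-dimethoxyphenyl)(trimethylsilyloxy)methyl]-3-methylideneoxolan-2-one | COc1ccc([C@@H](O[Si](C)(C)C)[C@H]2COC(=O)C2=C)cc1OC | intermediate
4 | (4R)-4-[(S)-(3,4-dimethoxyphenyl)(hydroxy)methyl]-3-methylideneoxolan-2-one | COc1ccc([C@@H](O)[C@H]2COC(=O)C2=C)cc1OC | intermediate
5 | (4R,5S)-5-(3,4-dimethoxyphenyl)-4-(hydroxymethyl)-3-methylideneoxolan-2-one | COc1ccc([C@H]2OC(=O)C(=C)[C@@H]2CO)cc1OC | intermediate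
6 | (4R,5S)-5-(3,4-dimethoxyphenyl)-3-methylidene-4-[(trityloxy)methyl]oxolan-2-one | COc1ccc([C@H]2OC(=O)C(=C)[C@@H]2COC(c3ccccc3)(c4ccccc4)c5ccccc5)cc1OC | intermediate
7 | 5-bromo-1,2,3-trimethoxybenzene | COc1cc(Br)cc(OC)c1OC | starting material
8 | 3,4,5-trimethoxyphenyllithium | [Li]c1cc(OC)c(OC)c(OC)c1 | intermediate
9 | lithium (4R,5S)-5-(3,4-dimethoxyphenyl)-3-methylidene-2-(3,4,5-trimethoxyphenyl)-4-[(trityloxy)methyl]oxolan-2-olate (both C2 epimers) | [Li+].COc1ccc([C@H]2OC([O-])(c3cc(OC)c(OC)c(OC)c3)C(=C)[C@@H]2COC(c4ccccc4)(c5ccccc5)c6ccccc6)cc1OC | intermediate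
10 | lithium (1S,2R)-1-(3,4-dimethoxyphenyl)-3-methylidene-4-oxo-4-(3,4,5-trimethoxyphenyl)-2-[(trityloxy)methyl]butan-1-olate | [Li+].COc1ccc([C@@H]([O-])[C@@H](COC(c2ccccc2)(c3ccccc3)c4ccccc4)C(=C)C(=O)c5cc(OC)c(OC)c(OC)c5)cc1OC | intermediate
11 | lithium [(4R,5S)-5-(3,4-dimethoxyphenyl)-4-[(trityloxy)methyl]oxolan-3-ylidene](3,4,5-trimethoxyphenyl)methanolate | [Li+].COc1ccc([C@H]2OCC(=C([O-])c3cc(OC)c(OC)c(OC)c3)[C@@H]2COC(c4ccccc4)(c5ccccc5)c6ccccc6)cc1OC | intermediate
12 | [(3R,4R,5S)-5-(3,4-dimethoxyphenyl)-4-[(trityloxy)methyl]oxolan-3-yl](3,4,5-trimethoxyphenyl)methanone | COc1ccc([C@H]2OC[C@H](C(=O)c3cc(OC)c(OC)c(OC)c3)[C@@H]2COC(c4ccccc4)(c5ccccc5)c6ccccc6)cc1OC | intermediate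
13 | [(3R,4R,5S)-5-(3,4-dimethoxyphenyl)-4-(hydroxymethyl)oxolan-3-yl](3,4,5-trimethoxyphenyl)methanone | COc1ccc([C@H]2OC[C@H](C(=O)c3cc(OC)c(OC)c(OC)c3)[C@@H]2CO)cc1OC | target

**Step count and risks**

Total steps: 4. Longest linear sequence: 4 steps (from 1 and 2 to 13).

Steps most likely to fail:

1. Step 3 (Proposed new method). The 5-endo-trig closure may be too slow, so that the opened alkoxide oligomerises by intermolecular conjugate addition or transfers its benzylic hydride to the enone. The aryllithium may add in conjugate fashion to the methylene lactone. Protonation of the enolate may show poor facial selectivity, or the centre α to the ketone may epimerise during work-up. The fallback uses known chemistry only, sets out from 6 and comes back at 12. DIBAL-H reduction of the lactone should give (1S,2R)-1-(3,4-dimethoxyphenyl)-3-methylidene-2-[(trityloxy)methyl]butane-1,4-diol F1. Mitsunobu cyclodehydration (PPh3, DIAD) closes the same O–CH2 bond on the primary allylic carbon and should give (2S,3R)-2-(3,4-dimethoxyphenyl)-4-methylidene-3-[(trityloxy)methyl]oxolane F2. Hydroboration with 9-BBN from the face away from CH2OTr, then H2O2/NaOH, should give the cis alcohol [(3S,4R,5S)-5-(3,4-dimethoxyphenyl)-4-[(trityloxy)methyl]oxolan-3-yl]methanol F3. DMP oxidation gives (3R,4R,5S)-5-(3,4-dimethoxyphenyl)-4-[(trityloxy)methyl]oxolane-3-carbaldehyde F4, which is used at once. Addition of aryllithium 8 at −78 °C gives [(3R,4R,5S)-5-(3,4-dimethoxyphenyl)-4-[(trityloxy)methyl]oxolan-3-yl](3,4,5-trimethoxyphenyl)methanol F5 as a carbinol mixture, and a second buffered DMP oxidation returns 12 without exposing the α-centre to base.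

2. Step 2. The acyl migration may stay incomplete, the freed primary alcohol or DBU may add in conjugate fashion to the methylene lactone (oligomerisation), or tritylation may lag behind these side reactions. The fallback sets out from 4 and comes back at 6. LiOH in THF/H2O at 0 °C should open the lactone to lithium (3R,4S)-4-(3,4-dimethoxyphenyl)-4-hydroxy-3-(hydroxymethyl)-2-methylidenebutanoate F6. TrCl in pyridine tritylates only the primary alcohol and, after mild acidification, gives (3R,4S)-4-(3,4-dimethoxyphenyl)-4-hydroxy-2-methylidene-3-[(trityloxy)methyl]butanoic acid F7. In F7 only the benzylic hydroxyl is left to lactonise, so carbodiimide lactonisation (EDC·HCl, DMAP) can give no lactone other than 6.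

3. Step 1. Enantioface control by the chromium catalyst may be insufficient, or anti selectivity may erode through an open transition state. The fallback sets out from 2 (with 1) and comes back at 4. Borylation of 2 with B2pin2 and the zerovalent palladium catalyst Pd2(dba)3 should give 3-[(4,4,5,5-tetramethyl-1,3,2-dioxaborolan-2-yl)methyl]furan-2(5H)-one F8. F8 then adds to 1 under catalysis by the chiral BINOL phosphoric acid TRIP (the enantiomer that gives the S carbinol) through a closed chair transition state that again translates the locked E-type geometry into the anti adduct; cleavage of the borate on work-up gives 4.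

**Further compounds**

F1 | step 3 | (1S,2R)-1-(3,4-dimethoxyphenyl)-3-methylidene-2-[(trityloxy)methyl]butane-1,4-diol | COc1ccc([C@@H](O)[C@@H](COC(c2ccccc2)(c3ccccc3)c4ccccc4)C(=C)CO)cc1OC
F2 | step 3 | (2S,3R)-2-(3,4-dimethoxyphenyl)-4-methylidene-3-[(trityloxy)methyl]oxolane | COc1ccc([C@H]2OCC(=C)[C@@H]2COC(c3ccccc3)(c4ccccc4)c5ccccc5)cc1OC
F3 | step 3 | [(3S,4R,5S)-5-(3,4-dimethoxyphenyl)-4-[(trityloxy)methyl]oxolan-3-yl]methanol | COc1ccc([C@H]2OC[C@H](CO)[C@@H]2COC(c3ccccc3)(c4ccccc4)c5ccccc5)cc1OC
F4 | step 3 | (3R,4R,5S)-5-(3,4-dimethoxyphenyl)-4-[(trityloxy)methyl]oxolane-3-carbaldehyde | COc1ccc([C@H]2OC[C@H](C=O)[C@@H]2COC(c3ccccc3)(c4ccccc4)c5ccccc5)cc1OC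
F5 | step 3 | [(3R,4R,5S)-5-(3,4-dimethoxyphenyl)-4-[(trityloxy)methyl]oxolan-3-yl](3,4,5-trimethoxyphenyl)methanol (carbinol epimers) | COc1ccc([C@H]2OC[C@H](C(O)c3cc(OC)c(OC)c(OC)c3)[C@@H]2COC(c4ccccc4)(c5ccccc5)c6ccccc6)cc1OC
F6 | step 2 | lithium (3R,4S)-4-(3,4-dimethoxyphenyl)-4-hydroxy-3-(hydroxymethyl)-2-methylidenebutanoate | [Li+].COc1ccc([C@@H](O)[C@@H](CO)C(=C)C(=O)[O-])cc1OC
F7 | step 2 | (3R,4S)-4-(3,4-dimethoxyphenyl)-4-hydroxy-2-methylidene-3-[(trityloxy)methyl]butanoic acid | COc1ccc([C@@H](O)[C@@H](COC(c2ccccc2)(c3ccccc3)c4ccccc4)C(=C)C(=O)O)cc1OC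
F8 | step 1 | 3-[(4,4,5,5-tetramethyl-1,3,2-dioxaborolan-2-yl)methyl]furan-2(5H)-one | CC1(C)OB(CC2=CCOC2=O)OC1(C)C
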